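**Retrosynthetic overview**
1. Atom labels (kaurane type): ring A is the cyclohexane C1–C5/C10 (C4 carries methyl C18 and carboxyl C19, C5 carries carboxyl C6, C10 carries methyl C20); the bicyclo[3.2.1]octane is C8, C9, C11–C16 (formyl C7 on C8, ketone C12, C16=C17).
2. After ester cleavage, the most hindered bond C9–C10 is cut into a tertiary C10 radical (from a C10 nitro group on ring A, fragment A) and the bicyclic enone C9=C11–C12=O (fragment B).
3. Ring A is opened at C2–C3. The enabling feature is the C19 carboxyl on the quaternary C4, next to the C6 carboxyl on C5: it makes C3=C4 an itaconate acceptor for a C2 radical, and the C18 methyl becomes the coupling partner that ends the radical sequence. The acyclic precursor comes from nitroethane, two acrylates and methyl glyoxylate.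
4. In fragment B the C13–C16 bond is cut (desymmetrizing 5-exo-dig cyclization of an achiral 4-propargylcyclohexanone), then C8–C15 (ester alkylation).
5. Ring order: ring A (C2–C3 bond) and, separately, the bicyclo[3.2.1]octane (C13–C16 bond); the two ring systems are joined last through C9–C10.

Key step: step 6

Assumption: the sense of induction in the two catalytic asymmetric steps (4 and 11) is found by trial; each catalyst is taken as the (pseudo)enantiomer that gives the drawn configuration.

**Step 1**
Reactants: 1 nitroethane; 2 tert-butyl acrylate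
Product: 3 tert-butyl 4-nitropentanoate (racemic)
Conditions: 1 (5 equiv), DBU (10 mol%), MeCN, 0 °C to rt
Reagents that add atoms: none
Why: Nitro-Michael addition of the nitronate to the acrylate, with excess nitroethane to suppress double addition; the new centre (later C10) needs no control because it becomes a radical in step 14.

**Step 2**
Reactants: 4 methyl acrylate; 5 methyl glyoxylate
Product: 6 dimethyl 2-hydroxy-3-methylidenebutanedioate (racemic)
Conditions: DABCO (20 mol%), 1,4-dioxane, rt
Reagents that add atoms: none
Why: Morita–Baylis–Hillman reaction of an acrylate with the highly electrophilic glyoxylate aldehyde.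

**Step 3**
Reactants: 6 dimethyl 2-hydroxy-3-methylidenebutanedioate
Product: 7 dimethyl 2-[(tert-butoxycarbonyl)oxy]-3-methylidenebutanedioate
Conditions: Boc2O, DMAP (5 mol%), CH2Cl2, 0 °C to rt
Reagents that add atoms: di-tert-butyl dicarbonate CC(C)(C)OC(=O)OC(=O)OC(C)(C)C
Why: Standard O-acylation of the secondary allylic alcohol to the Morita–Baylis–Hillman carbonate.

**Step 4**
Reactants: 7 dimethyl 2-[(tert-butoxycarbonyl)oxy]-3-methylidenebutanedioate; 3 tert-butyl 4-nitropentanoate
Product: 8 1-tert-butyl 4,5-dimethyl (3RS,4R)-3-methyl-3-nitrohex-5-ene-1,4,5-tricarboxylate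
Conditions: (DHQ)2PHAL or (DHQD)2PHAL (10 mol%, the pseudoenantiomer that furnishes (3RS,4R)-8), toluene, 0 °C to rt
Reagents that add atoms: none
Why: Chiral tertiary-amine (Lewis base) catalysed asymmetric allylic alkylation of a Morita–Baylis–Hillman carbonate (SN2′/SN2′): the amine adds at the methylidene carbon and expels tert-butyl carbonate, the nitronate of 3 then attacks C5 of the chiral allylammonium ion and releases the catalyst, so C5 is set by the alkaloid while C10 forms as an epimer mixture that is erased in step 14.

**Step 5**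
Reactants: 8 1-tert-butyl 4,5-dimethyl (3RS,4R)-3-methyl-3-nitrohex-5-ene-1,4,5-tricarboxylate
Product: 9 (4RS,5R)-5,6-bis(methoxycarbonyl)-4-methyl-4-nitrohept-6-enoic acid
Conditions: TFA, CH2Cl2 (1:4), 0 °C to rt
Reagents that add atoms: none
Why: Acidolysis of the tert-butyl ester only; the acidic medium avoids base-induced loss of nitrite and migration of the methylidene, so C5 is not touched.

**Step 6**
Reactants: 9 (4RS,5R)-5,6-bis(methoxycarbonyl)-4-methyl-4-nitrohept-6-enoic acid
Product: 10 dimethyl (1R,2R,3RS)-1,3-dimethyl-3-nitrocyclohexane-1,2-dicarboxylate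
Conditions: Pt anode, Pt cathode, divided cell, constant current (ca. 0.2 A cm⁻²), AcOH (20 equiv), KOH (0.05 equiv per equiv of total acid), MeOH, 10 °C
Reagents that add atoms: acetic acid CC(=O)O
Why: Proposed new method: anodic (Kolbe) oxidation of the carboxylate of 9 at platinum should give, after loss of CO2, the primary C2 radical, which attacks the unsubstituted C3 terminus of the itaconate; the resulting tertiary α-ester radical at C4, too electron-poor to be oxidized further, should be captured by methyl radicals formed at the same anode from the large excess of acetic acid. The closest known reaction type is the Kolbe electrolysis of unsaturated acids with 5-exo radical cyclization and mixed coupling with a co-acid radical, together with mixed Kolbe couplings of malonic half-ester (α-ester) radicals. Ring A is closed in the 6-endo-trig mode by the C2–C3 bond, since 5-exo attack at the fully substituted, ester-bearing C4 is disfavoured by sterics and polarity. The new quaternary centre C4 is controlled by C5: allylic strain turns the C5 ester pseudo-axial beside the planar ester-substituted radical, methyl adds to the opposite face, and C18 ends trans and C19 cis to C6 as in the target. The step needs ring closure to outrun coupling of the open-chain radical and 1,5-hydrogen transfer from C5–H, which the polarized acrylate and the quaternary C10 (gem-disubstituent effect) should secure, and it needs coupling of the C4 radical with methyl to outrun disproportionation. The nitro group is kept from the cathode by the divided cell, and the C10 epimer mixture is carried on.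

**Step 7**
Reactants: 11 ethyl 1,4-dioxaspiro[4.5]decane-8-carboxylate; 12 3-bromoprop-1-yne
Product: 14 ethyl 8-(prop-2-yn-1-yl)-1,4-dioxaspiro[4.5]decane-8-carboxylate, via lithium ester enolate 13 (not isolated)
Conditions: LDA (LiN(i-Pr)2, commercial solution, 1.1 equiv), THF, −78 °C; then 12, −78 to 0 °C
Reagents that add atoms: none
Why: Ester enolate alkylation with a reactive propargylic bromide creates the quaternary carbon C8, which is not yet stereogenic.

**Step 8**
Reactants: 14 ethyl 8-(prop-2-yn-1-yl)-1,4-dioxaspiro[4.5]decane-8-carboxylate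
Product: 15 [8-(prop-2-yn-1-yl)-1,4-dioxaspiro[4.5]decan-8-yl]methanol
Conditions: LiAlH4, THF, 0 °C; aqueous work-up
Reagents that add atoms: none
Why: Hydride reduction of the neopentyl ester to the primary alcohol (C7); ketal and alkyne are inert at 0 °C.

**Step 9**
Reactants: 15 [8-(prop-2-yn-1-yl)-1,4-dioxaspiro[4.5]decan-8-yl]methanol
Product: 16 tert-butyldimethyl{[8-(prop-2-yn-1-yl)-1,4-dioxaspiro[4.5]decan-8-yl]methoxy}silane
Conditions: TBSCl, imidazole, DMF, rt
Reagents that add atoms: tert-butyldimethylsilyl chloride CC(C)(C)[Si](C)(C)Cl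
Why: Standard silylation masks the C7 hydroxyl so that it cannot add to the activated alkyne or to the ketone in step 11.

**Step 10**
Reactants: 16 tert-butyldimethyl{[8-(prop-2-yn-1-yl)-1,4-dioxaspiro[4.5]decan-8-yl]methoxy}silane
Product: 17 4-{[(tert-butyldimethylsilyl)oxy]methyl}-4-(prop-2-yn-1-yl)cyclohexan-1-one
Conditions: PPTS (cat.), acetone/H2O (10:1), 60 °C
Reagents that add atoms: water O
Why: Mild acid hydrolysis of the dioxolane, which a primary TBS ether should survive, gives the achiral ketone (future C12).

**Step 11**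
Reactants: 17 4-{[(tert-butyldimethylsilyl)oxy]methyl}-4-(prop-2-yn-1-yl)cyclohexan-1-one
Product: 18 (1R,5R)-5-{[(tert-butyldimethylsilyl)oxy]methyl}-7-methylidenebicyclo[3.2.1]octan-2-one
Conditions: Cu(OTf)2 (5 mol%), DTBM-MeO-BIPHEP (6 mol%) of the handedness that delivers (1R,5R)-18, cyclohexylamine (20 mol%), 1,4-dioxane, 40 °C
Reagents that add atoms: none
Why: Cooperative enamine/copper π-acid catalysed 5-exo-dig carbocyclization (Conia-ene type) of an alkyne-linked cyclohexanone, a precedented desymmetrization: the chiral copper–phosphine complex selects the enamine carbon C13 over its enantiotopic twin, and because the propargyl tether can only bridge on its own face, C8 and C13 are set together and C16=C17 is formed.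

**Step 12**
Reactants: 18 (1R,5R)-5-{[(tert-butyldimethylsilyl)oxy]methyl}-7-methylidenebicyclo[3.2.1]octan-2-one
Product: 19 (1R,5R)-5-(hydroxymethyl)-7-methylidenebicyclo[3.2.1]octan-2-one
Conditions: HF·pyridine, THF, 0 °C to rt
Reagents that add atoms: none
Why: Fluoride-mediated desilylation; ketone and exocyclic alkene are inert and no stereocentre is touched.

**Step 13**
Reactants: 19 (1R,5R)-5-(hydroxymethyl)-7-methylidenebicyclo[3.2.1]octan-2-one
Product: 21 (1R,5R)-6-methylidene-4-oxobicyclo[3.2.1]oct-2-ene-1-carbaldehyde, via saturated keto aldehyde 20 (not isolated)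
Conditions: IBX (4 equiv), DMSO, rt, then 75 °C
Reagents that add atoms: none
Why: IBX oxidation of the primary alcohol to the non-enolizable aldehyde followed by IBX dehydrogenation of the ketone; C13 is a bridgehead, so only C11 can be desaturated and the enone is C9=C11–C12=O.

**Step 14**
Reactants: 10 dimethyl (1R,2R,3RS)-1,3-dimethyl-3-nitrocyclohexane-1,2-dicarboxylate; 21 (1R,5R)-6-methylidene-4-oxobicyclo[3.2.1]oct-2-ene-1-carbaldehyde
Product: 22 dimethyl (1R,2S,3S)-3-[(1R,2S,5R)-1-formyl-6-methylidene-4-oxobicyclo[3.2.1]octan-2-yl]-1,3-dimethylcyclohexane-1,2-dicarboxylate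
Conditions: 10 (2 equiv), Bu3SnH (2.5 equiv, syringe pump), AIBN (0.3 equiv), benzene, 80 °C
Reagents that add atoms: none
Why: Denitrative Giese reaction: the tin radical cleaves the tertiary C10–NO2 bond, the planar C10 radical adds to C9 of the enone on the face anti to the C15–C16 bridge (axial attack, cis to C7) and through its own face anti to the neighbouring C5 and C4 ester groups, so C9 and C10 are set, both C10 epimers of 10 converge, and Bu3SnH quenches the α-keto radical.

**Step 15**
Reactants: 22 dimethyl (1R,2S,3S)-3-[(1R,2S,5R)-1-formyl-6-methylidene-4-oxobicyclo[3.2.1]octan-2-yl]-1,3-dimethylcyclohexane-1,2-dicarboxylate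
Product: 23 (1R,2S,3S)-3-[(1R,2S,5R)-1-formyl-6-methylidene-4-oxobicyclo[3.2.1]octan-2-yl]-1,3-dimethylcyclohexane-1,2-dicarboxylic acid (CNP0320711.1)
Conditions: n-PrSLi (10 equiv), HMPA, rt; then aqueous HCl to pH 2–3
Reagents that add atoms: none
Why: SN2 O-demethylation of both esters by thiolate at the methyl carbons, which does not depend on the shielding of the C19 and C6 carbonyls; the non-enolizable aldehyde, the ketone and the exocyclic alkene should survive and no stereocentre is touched.

**Compound list**
1 | nitroethane | CC[N+](=O)[O-] | starting material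
2 | tert-butyl acrylate | C=CC(=O)OC(C)(C)C | starting material
3 | tert-butyl 4-nitropentanoate (racemic) | CC(CCC(=O)OC(C)(C)C)[N+](=O)[O-] | intermediate
4 | methyl acrylate | C=CC(=O)OC | starting material
5 | methyl glyoxylate | O=CC(=O)OC | starting material
6 | dimethyl 2-hydroxy-3-methylidenebutanedioate (racemic) | COC(=O)C(O)C(=C)C(=O)OC | intermediate
7 | dimethyl 2-[(tert-butoxycarbonyl)oxy]-3-methylidenebutanedioate (racemic) | COC(=O)C(OC(=O)OC(C)(C)C)C(=C)C(=O)OC | intermediate
8 | 1-tert-butyl 4,5-dimethyl (3RS,4R)-3-methyl-3-nitrohex-5-ene-1,4,5-tricarboxylate | CC(C)(C)OC(=O)CCC(C)([N+](=O)[O-])[C@H](C(=O)OC)C(=C)C(=O)OC | intermediate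
9 | (4RS,5R)-5,6-bis(methoxycarbonyl)-4-methyl-4-nitrohept-6-enoic acid | OC(=O)CCC(C)([N+](=O)[O-])[C@H](C(=O)OC)C(=C)C(=O)OC | intermediate
10 | dimethyl (1R,2R,3RS)-1,3-dimethyl-3-nitrocyclohexane-1,2-dicarboxylate (fragment A) | [O-][N+](=O)C1(C)CCC[C@@](C)(C(=O)OC)[C@H]1C(=O)OC | intermediate
11 | ethyl 1,4-dioxaspiro[4.5]decane-8-carboxylate | CCOC(=O)C1CCC2(CC1)OCCO2 | starting material
12 | 3-bromoprop-1-yne (propargyl bromide) | C#CCBr | starting material
13 | lithium ester enolate of 11 | CCOC(O[Li])=C1CCC2(CC1)OCCO2 | intermediate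
14 | ethyl 8-(prop-2-yn-1-yl)-1,4-dioxaspiro[4.5]decane-8-carboxylate | CCOC(=O)C1(CC#C)CCC2(CC1)OCCO2 | intermediate
15 | [8-(prop-2-yn-1-yl)-1,4-dioxaspiro[4.5]decan-8-yl]methanol | OCC1(CC#C)CCC2(CC1)OCCO2 | intermediate
16 | tert-butyldimethyl{[8-(prop-2-yn-1-yl)-1,4-dioxaspiro[4.5]decan-8-yl]methoxy}silane | CC(C)(C)[Si](C)(C)OCC1(CC#C)CCC2(CC1)OCCO2 | intermediate
17 | 4-{[(tert-butyldimethylsilyl)oxy]methyl}-4-(prop-2-yn-1-yl)cyclohexan-1-one | CC(C)(C)[Si](C)(C)OCC1(CC#C)CCC(=O)CC1 | intermediate
18 | (1R,5R)-5-{[(tert-butyldimethylsilyl)oxy]methyl}-7-methylidenebicyclo[3.2.1]octan-2-one | C=C1C[C@]2(CO[Si](C)(C)C(C)(C)C)C[C@H]1C(=O)CC2 | intermediate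
19 | (1R,5R)-5-(hydroxymethyl)-7-methylidenebicyclo[3.2.1]octan-2-one | C=C1C[C@]2(CO)C[C@H]1C(=O)CC2 | intermediate
20 | (1R,5R)-6-methylidene-4-oxobicyclo[3.2.1]octane-1-carbaldehyde | C=C1C[C@]2(C=O)C[C@H]1C(=O)CC2 | intermediate
21 | (1R,5R)-6-methylidene-4-oxobicyclo[3.2.1]oct-2-ene-1-carbaldehyde (fragment B) | C=C1C[C@]2(C=O)C[C@H]1C(=O)C=C2 | intermediate
22 | dimethyl (1R,2S,3S)-3-[(1R,2S,5R)-1-formyl-6-methylidene-4-oxobicyclo[3.2.1]octan-2-yl]-1,3-dimethylcyclohexane-1,2-dicarboxylate | C=C1C[C@]2(C=O)C[C@H]1C(=O)C[C@H]2[C@]1(C)CCC[C@@](C)(C(=O)OC)[C@H]1C(=O)OC | intermediate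
23 | (1R,2S,3S)-3-[(1R,2S,5R)-1-formyl-6-methylidene-4-oxobicyclo[3.2.1]octan-2-yl]-1,3-dimethylcyclohexane-1,2-dicarboxylic acid | C=C1C[C@]2(C=O)C[C@H]1C(=O)C[C@H]2[C@]1(C)CCC[C@@](C)(C(=O)O)[C@H]1C(=O)O | target

**Step count**
Total: 15 steps. Longest linear sequence: 9 steps (steps 7–15).

**Steps most likely to fail**

Step 6 (Proposed new method). The open-chain C2 radical may couple with methyl before it cyclizes, may take the activated C5–H by 1,5-hydrogen transfer, or the tertiary C4 radical may disproportionate with methyl instead of coupling; face selection at C4 may also be incomplete. Fallback, setting out from 9: a photoredox decarboxylative radical conjugate addition run intramolecularly (Ir[dF(CF3)ppy]2(dtbbpy)PF6, K2HPO4, DMF, blue LEDs) forms the radical at very low stationary concentration and ends by reduction and protonation of the cyclized α-ester radical. It should give dimethyl (1RS,2R,3RS)-3-methyl-3-nitrocyclohexane-1,2-dicarboxylate F1. Kinetic deprotonation of the less hindered C4–H with LDA (LiN(i-Pr)2, THF, −78 °C) and alkylation with MeI anti to the C5 ester would then return to 10.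

Step 14. Hydrogen transfer from the tin hydride may reach the tertiary C10 radical before it adds to the hindered C9, the tin radical may reduce the enone, or face selection may be insufficient. Fallback, setting out from 10: reduction of the nitro group (Zn, AcOH) should give the α-tertiary amine dimethyl (1R,2R,3RS)-3-amino-1,3-dimethylcyclohexane-1,2-dicarboxylate F2. Condensation with 2,4,6-trimethoxybenzaldehyde should give the imine dimethyl (1R,2R,3RS)-1,3-dimethyl-3-{[(2,4,6-trimethoxyphenyl)methylidene]amino}cyclohexane-1,2-dicarboxylate F3. A photoredox deaminative Giese reaction of F3 with 21 (organic photocatalyst 4CzIPN, blue LEDs) proceeds through the imidoyl radical and β-scission to the same C10 radical with loss of the aryl nitrile, with no stoichiometric hydrogen donor present, and would come back to the route at 22.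

Step 4. The ester-substituted carbonate may give low enantioselectivity, and the basic medium may cause E1cB loss of nitrite from the β-nitro ester or migration of the methylidene into conjugation. Fallback, setting out from 3: an iminium-catalysed asymmetric Michael addition to methyl (E)-4-oxobut-2-enoate (diarylprolinol silyl ether, benzoic acid) should give 6-tert-butyl 1-methyl (2R,3RS)-3-methyl-3-nitro-2-(2-oxoethyl)hexanedioate F4, with C5 set by the catalyst. α-Methylenation of the aldehyde (aqueous formaldehyde, pyrrolidine, propionic acid) should give 6-tert-butyl 1-methyl (2R,3RS)-3-methyl-3-nitro-2-(3-oxoprop-1-en-2-yl)hexanedioate F5. Pinnick oxidation (NaClO2, NaH2PO4, 2-methyl-2-butene) should give 2-[(2R,3RS)-6-(tert-butoxy)-1-methoxy-3-methyl-3-nitro-1,6-dioxohexan-2-yl]prop-2-enoic acid F6, and esterification with TMSCHN2 would come back to the route at 8.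

**Further compounds**
F1 | step 6 | dimethyl (1RS,2R,3RS)-3-methyl-3-nitrocyclohexane-1,2-dicarboxylate | [O-][N+](=O)C1(C)CCCC(C(=O)OC)[C@H]1C(=O)OC
F2 | step 14 | dimethyl (1R,2R,3RS)-3-amino-1,3-dimethylcyclohexane-1,2-dicarboxylate | NC1(C)CCC[C@@](C)(C(=O)OC)[C@H]1C(=O)OC
F3 | step 14 | dimethyl (1R,2R,3RS)-1,3-dimethyl-3-{[(2,4,6-trimethoxyphenyl)methylidene]amino}cyclohexane-1,2-dicarboxylate | COc1cc(OC)c(C=NC2(C)CCC[C@@](C)(C(=O)OC)[C@H]2C(=O)OC)c(OC)c1
F4 | step 4 | 6-tert-butyl 1-methyl (2R,3RS)-3-methyl-3-nitro-2-(2-oxoethyl)hexanedioate | CC(C)(C)OC(=O)CCC(C)([N+](=O)[O-])[C@H](C(=O)OC)CC=O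
F5 | step 4 | 6-tert-butyl 1-methyl (2R,3RS)-3-methyl-3-nitro-2-(3-oxoprop-1-en-2-yl)hexanedioate | CC(C)(C)OC(=O)CCC(C)([N+](=O)[O-])[C@H](C(=O)OC)C(=C)C=O
F6 | step 4 | 2-[(2R,3RS)-6-(tert-butoxy)-1-methoxy-3-methyl-3-nitro-1,6-dioxohexan-2-yl]prop-2-enoic acid | CC(C)(C)OC(=O)CCC(C)([N+](=O)[O-])[C@H](C(=O)OC)C(=C)C(=O)O
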